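4 questions stand on the board, and one straight line should answer them.

| setting | amber | blue | midnight | winter | autumn |
|---|---|---|---|---|---|
| substrate | 0.40 M | 1.6 M | 0.80 M | 0.80 M | 0.80 M |
| gas | 65 mM (held) | 65 mM (held) | 65 mM (held) | 65 mM (held) | 65 mM (held) |
| temperature | 89 °C | 97 °C | 100 °C | 85 °C |  |
| remark | run made earlier | run made earlier |  |  | at 85 °C until 10 min, from then on at 100 °C |
| time |  |  | 30 min | 30 min | 30 min |

| run | time / min | ring / % |
|---|---|---|
| amber | 5.00 | 4 |
| amber | 15.0 | 12 |
| amber | 25.0 | 27 |
| amber | 40.0 | 47 |
| amber | 60.0 | 60 |
| blue | 8.00 | 10 |
| blue | 15.0 | 18 |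
| blue | 20.0 | 26 |
| blue | 30.0 | 40 |
| blue | 40.0 | 47 |

(readings scatter by 2 percentage points)

- the flask with the highest amount of ring, in percent of the substrate charged ("all alike" if they lie within 1.5 percentage points) (midnight / winter / autumn / all alike)
- final ring, as a percentage of the substrate charged, in midnight
- final ring, as a percentage of the substrate charged, in winter
- final ring, as a percentage of the substrate charged, in autumn

- at the start none of the gas is in solution

What do the curves do? They crawl, then run straight, and the straight part, in fractions of the charge, misses the origin. So ring seems to come from something that has to fill first.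

How do you measure that? By the lag, the time at which the straight part, carried back, meets zero. Amber, between 15.0 min and 40.0 min, climbs 0.0140 min⁻¹ of its charge, with a lag of 6.43 min. Blue, between 15.0 min and 30.0 min, climbs 0.0147 min⁻¹, with a lag of 2.73 min.

And at the flasks' temperatures? Taking the lag as exponential in temperature through these two readings gives 9.87 min at 85 °C and 1.98 min at 100 °C. Call the second the hot lag, the estimated time a flask at 100 °C spends filling before ring runs straight.

But the two slopes are nearly equal while the amber lag is longer than the blue one. Why trust the lags? The runs differ in charge as well as heat, 0.40 M against 1.6 M, so these slopes do not separate the two, and each lag rests on readings with a scatter of 2 percentage points. I assume one clock for both and set the difference in charge aside, so my slope scales inversely with the lag: 0.0202 min⁻¹ hot and 0.00912 min⁻¹ cold.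

Your answers? Midnight gives 56.7 % and winter 18.4 %. In autumn the cold lag of 9.87 min about equals the 10 min spent cold, so I count 20.0 min of hot slope, 40.5 %. Midnight comes first.

The forecast also names midnight, with 50 %, 23 % and 41 %, lower than mine in midnight and higher in winter, and it warns that “the activation energy is poorly defined”.

The simulation puts midnight highest: midnight 54.7 %, winter 19.6 %, autumn 51.1 %, so my autumn stands 11 points short. At 4.66 min in midnight, each step taken net, the activator is made 1.01 times as fast as it is used, a pseudo-first-order first step with a substrate half-life by that step of 6.5 min, while activated form, with a half-life towards ring of 7.2 min, is made 1.90 times as fast as it is used. Autumn at 10.0 min held 34.7 % activated form beside 3.65 % ring, and over its hot stretch ring then rose on average at 0.0237 min⁻¹, faster than my 0.0202 min⁻¹.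

    substrate + activator → activated form (k = 0.0300 M⁻¹ s⁻¹, Ea = 55.0 kJ mol⁻¹)
    activated form → ring (k = 0.00160 s⁻¹, Ea = 115 kJ mol⁻¹)
    substrate + activated form → open dimer (k = 8.60 × 10⁻⁴ M⁻¹ s⁻¹, Ea = 93.0 kJ mol⁻¹)
    substrate + ring → side product (k = 0.00240 M⁻¹ s⁻¹, Ea = 80.0 kJ mol⁻¹)
    gas ⇌ activator, rate k5*(csat - [activator]) (kL = 0.160 s⁻¹)
    (constants at 100 °C)

Midnight read at 8.0 min: the hot lag leaves 6.02 min of slope, which gives 12.2 % ring. The computed ring there is 14.6 %.

The readings were computed from invented constants; scatter was added.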